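**Retrosynthetic overview**
1. Feature: ring B carries oxygen at C1', C2' and C4'. The free C2'–OH is meta to C4'–OCH3 and ortho to the C1' oxygen bound to C6 of ring A (benzoate: C1 CO2CH3, C2 OH, C4 CH3), and C6' carries CH2OAc. A phenol with an alkoxy group meta to it is the pattern that a vinylketene and an ynol ether leave on benzannulation.
2. Endgame disconnections: the acetyl–O bond on the C6' CH2OH group (ester made last, on the alcohol only), then the MOM group (ring A C2–O) and the TBS group (C6' CH2–O).
3. Key disconnection: C2'–C3', C4'–C5' and C1'–C2' of ring B. This leads back to methoxyacetylene and an acyclic α'-diazo β-aryloxy enone whose β-oxygen is already the C6 oxygen of ring A.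
4. The diazo enone comes from its methyl ketone by detrifluoroacetylative diazo transfer. The ketone comes from the mono-MOM ring A phenol and a β-iodo enone by vinylic substitution (C1'–O bond). The iodo enone comes from but-3-yn-2-one, MgI2 and formaldehyde (C6'–CH2 bond).
5. Ring order: ring A is bought complete; ring B is the only ring formed, in step 7.

Key step: step 7

Assumption: methyl 2,6-dihydroxy-4-methylbenzoate is taken as a catalogue compound, so ring A enters with its ester carbon already between the two oxygens; the target has no stereocentre, and only alkene geometry is tracked.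

Step 1
Reactants: 1 methyl 2,6-dihydroxy-4-methylbenzoate
Product: 2 methyl 2-hydroxy-6-(methoxymethoxy)-4-methylbenzoate
Conditions: MOMCl (1.05 equiv), i-Pr2NEt, CH2Cl2, 0 °C → rt
Reagents that add atoms: chloromethyl methyl ether (MOMCl) COCCl
Why: Williamson-type O-alkylation of a phenol with a chloromethyl ether; the two hydroxyls of 1 are equivalent, and after the first alkylation the remaining one is held by a strong hydrogen bond to the ester carbonyl, so one equivalent of MOMCl with an amine base should stop at the mono-ether.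

Step 2
Reactants: 3 but-3-yn-2-one
Product: 5 (3Z)-3-(hydroxymethyl)-4-iodobut-3-en-2-one, via iodomagnesium iodoallenolate 4 (not isolated)
Conditions: MgI2 (1.2 equiv), CH2O (gas from cracked paraformaldehyde), CH2Cl2, −20 → 0 °C; then H2O
Reagents that add atoms: magnesium iodide [Mg+2].[I-].[I-]; formaldehyde C=O
Why: Halo-aldol (β-iodo Morita–Baylis–Hillman) reaction: iodide adds in conjugate fashion to the Mg-activated ynone and allenolate 4 is hydroxymethylated at its α-carbon, formaldehyde approaching in the plane of the CHI terminus from the hydrogen side, which puts iodine cis to acetyl (Z) and places halogen, CH2OH and acetyl without regiochemical ambiguity.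

Step 3
Reactants: 5 (3Z)-3-(hydroxymethyl)-4-iodobut-3-en-2-one
Product: 6 (3Z)-3-{[(tert-butyldimethylsilyl)oxy]methyl}-4-iodobut-3-en-2-one
Conditions: TBSOTf, 2,6-lutidine, CH2Cl2, −78 °C
Reagents that add atoms: tert-butyldimethylsilyl triflate CC(C)(C)[Si](C)(C)OS(=O)(=O)C(F)(F)F
Why: Silylation of a primary alcohol with a silyl triflate; the hindered, non-nucleophilic base is chosen because imidazole or DMAP could displace the vinylic iodide, and at −78 °C the methyl ketone should not be enol-silylated.

Step 4
Reactants: 2 methyl 2-hydroxy-6-(methoxymethoxy)-4-methylbenzoate; 6 (3Z)-3-{[(tert-butyldimethylsilyl)oxy]methyl}-4-iodobut-3-en-2-one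
Product: 7 methyl 2-{[(1E)-2-{[(tert-butyldimethylsilyl)oxy]methyl}-3-oxobut-1-en-1-yl]oxy}-6-(methoxymethoxy)-4-methylbenzoate
Conditions: Cs2CO3, MeCN, 0 °C → rt
Reagents that add atoms: none
Why: Vinylic nucleophilic substitution by addition–elimination, known for phenols and β-halovinyl ketones: the phenoxide of 2 adds to the vinylogous acyl iodide and the enolate expels iodide, a far better leaving group than silyloxide; bond rotation in the enolate and reversible re-addition should favour the more stable E enol ether, and any Z isomer is harmless because both geometries converge in step 7.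

Step 5
Reactants: 7 methyl 2-{[(1E)-2-{[(tert-butyldimethylsilyl)oxy]methyl}-3-oxobut-1-en-1-yl]oxy}-6-(methoxymethoxy)-4-methylbenzoate
Product: 10 methyl 2-{[(1E)-2-{[(tert-butyldimethylsilyl)oxy]methyl}-4-diazo-3-oxobut-1-en-1-yl]oxy}-6-(methoxymethoxy)-4-methylbenzoate, via lithium enolate 8 (not isolated), via trifluoroacetyl diketone 9 (not isolated)
Conditions: LiN(SiMe3)2, THF, −78 °C; CF3CO2CH2CF3, −78 °C; cold dilute aq HCl wash; then MsN3, Et3N, H2O (1 equiv), MeCN, rt
Reagents that add atoms: methanesulfonyl azide CS(=O)(=O)N=[N+]=[N-] (the N2 unit of 10); 2,2,2-trifluoroethyl trifluoroacetate FC(F)(F)COC(=O)C(F)(F)F (CF3CO group of 9 only); LiN(SiMe3)2 [Li]N([Si](C)(C)C)[Si](C)(C)C (lithium of 8 only)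
Why: Detrifluoroacetylative diazo transfer (a Regitz-type transfer to an activated ketone): a plain methyl ketone does not accept a diazo group, so the kinetic α' enolate 8 is first C-acylated, and the acidic diketone 9 then takes N2 from mesyl azide and loses the trifluoroacetyl group as the N-acylsulfonamide, under conditions standard for enones that should spare the ester, MOM, TBS and enol ether.

Step 6
Reactants: 11 chloroacetaldehyde dimethyl acetal (2-chloro-1,1-dimethoxyethane)
Product: 13 methoxyacetylene (methoxyethyne), via sodium methoxyacetylide 12 (not isolated)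
Conditions: NaNH2 (3 equiv), NH3(l), −33 °C; then cold sat. aq NaCl; distil (bp about 23 °C), store as a cold CH2Cl2 solution
Reagents that add atoms: NaNH2 [Na+].[NH2-] (sodium of 12 only; no atom other than hydrogen reaches 13)
Why: Base-induced double β-elimination, the standard preparation of alkoxyacetylenes: NaNH2 removes methanol and then HCl from the chloroacetal, and a third equivalent holds the product as acetylide 12 until the aqueous quench.

Step 7
Reactants: 10 methyl 2-{[(1E)-2-{[(tert-butyldimethylsilyl)oxy]methyl}-4-diazo-3-oxobut-1-en-1-yl]oxy}-6-(methoxymethoxy)-4-methylbenzoate; 13 methoxyacetylene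
Product: 18 methyl 2-[2-{[(tert-butyldimethylsilyl)oxy]methyl}-6-hydroxy-4-methoxyphenoxy]-6-(methoxymethoxy)-4-methylbenzoate, via vinylketene 14 (not isolated), via 4-alkenyl-3-methoxycyclobutenone 15 (not isolated), via dienylketene 16 (not isolated), via cyclohexa-2,4-dienone 17 (not isolated)
Conditions: 13 (5 equiv), CH2Cl2 (0.05 M), hν (450 W medium-pressure Hg lamp, Pyrex), 0 °C, dry-ice condenser; evaporate excess 13; PhMe, 90 °C
Reagents that add atoms: none
Why: Proposed new method: light expels N2 from 10 with 1,2-shift of the alkenyl group (Wolff rearrangement) to give the β-aryloxy vinylketene 14, which adds methoxyacetylene across its C=C bond in a [2+2] cycloaddition, the nucleophilic CH terminus of the ynol ether bonding to the ketene carbonyl carbon (C2'–C3') and the methoxy-bearing carbon to the former diazo carbon (C4'–C5'), to give cyclobutenone 15. On heating, 15 opens in a reversible 4π electrocyclic step to dienylketene 16, ring B is closed by a 6π electrocyclisation that joins the ketene carbon to the aryloxy-bearing CH (C1'–C2'), and dienone 17 tautomerises to phenol 18. The closest known reaction type is the Danheiser benzannulation in its diazo ketone form with alkoxyacetylenes, established for alkyl-, aryl- and ring-fused vinylketenes, whereas an oxygen substituent on the vinylketene terminus is untested. It should be tolerated because the aryloxy group sits on the carbon remote from the ketene, leaves the electrophilic ketene carbon open to the ynol ether, and as a donor on the triene terminus should help the 6π closure, the E geometry of 10 turning it outward. No stereocentre remains, since the sp3 carbons of 15 and 17 become aromatic and either alkene geometry leads to the same arene. The step needs regioselectivity in the [2+2] event, secured by the polarisation of methoxyacetylene, and chemoselective capture of the ketenes, secured by the MOM and TBS masks, by the excess of alkyne during irradiation and by its removal before heating.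

Step 8
Reactants: 18 methyl 2-[2-{[(tert-butyldimethylsilyl)oxy]methyl}-6-hydroxy-4-methoxyphenoxy]-6-(methoxymethoxy)-4-methylbenzoate
Product: 19 methyl 2-hydroxy-6-[2-hydroxy-6-(hydroxymethyl)-4-methoxyphenoxy]-4-methylbenzoate
Conditions: HCl (1.25 M in MeOH), rt → 40 °C
Reagents that add atoms: none
Why: Acid-catalysed solvolysis (transacetalisation of the MOM acetal and methanolysis of the primary silyl ether in one operation): methanol makes ester exchange degenerate and holds back lactonisation, the acid medium avoids a C2' phenoxide that could start a Smiles rearrangement on the ester-activated ring A, and the benzylic alcohol should not ionise because the C2' and C4' oxygens are meta to C6'.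

Step 9
Reactants: 19 methyl 2-hydroxy-6-[2-hydroxy-6-(hydroxymethyl)-4-methoxyphenoxy]-4-methylbenzoate
Product: 20 betaethrin A, methyl 2-{2-[(acetyloxy)methyl]-6-hydroxy-4-methoxyphenoxy}-6-hydroxy-4-methylbenzoate
Conditions: AcOH (3 equiv), PPh3, DIAD, THF, 0 °C → rt
Reagents that add atoms: acetic acid CC(=O)O
Why: Mitsunobu esterification, known to be chemoselective for phenolic benzyl alcohols: only the primary alcohol is activated as its oxyphosphonium salt, and acetic acid, far more acidic than either phenol and used in excess, supplies the nucleophile, so both phenols should stay free under neutral conditions.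

**Compound list**
1 | methyl 2,6-dihydroxy-4-methylbenzoate | COC(=O)c1c(O)cc(C)cc1O | starting material
2 | methyl 2-hydroxy-6-(methoxymethoxy)-4-methylbenzoate | COC(=O)c1c(O)cc(C)cc1OCOC | intermediate
3 | but-3-yn-2-one | CC(=O)C#C | starting material
4 | iodomagnesium 4-iodobuta-2,3-dien-2-olate | CC(O[Mg]I)=C=CI | intermediate
5 | (3Z)-3-(hydroxymethyl)-4-iodobut-3-en-2-one | CC(=O)/C(CO)=C\I | intermediate
6 | (3Z)-3-{[(tert-butyldimethylsilyl)oxy]methyl}-4-iodobut-3-en-2-one | CC(=O)/C(CO[Si](C)(C)C(C)(C)C)=C\I | intermediate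
7 | methyl 2-{[(1E)-2-{[(tert-butyldimethylsilyl)oxy]methyl}-3-oxobut-1-en-1-yl]oxy}-6-(methoxymethoxy)-4-methylbenzoate | COC(=O)c1c(OCOC)cc(C)cc1O/C=C(CO[Si](C)(C)C(C)(C)C)/C(C)=O | intermediate
8 | lithium (3E)-3-{[(tert-butyldimethylsilyl)oxy]methyl}-4-[2-(methoxycarbonyl)-3-(methoxymethoxy)-5-methylphenoxy]buta-1,3-dien-2-olate | COC(=O)c1c(OCOC)cc(C)cc1O/C=C(CO[Si](C)(C)C(C)(C)C)/C(=C)O[Li] | intermediate
9 | methyl 2-{[(1E)-2-{[(tert-butyldimethylsilyl)oxy]methyl}-6,6,6-trifluoro-3,5-dioxohex-1-en-1-yl]oxy}-6-(methoxymethoxy)-4-methylbenzoate | COC(=O)c1c(OCOC)cc(C)cc1O/C=C(CO[Si](C)(C)C(C)(C)C)/C(=O)CC(=O)C(F)(F)F | intermediate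
10 | methyl 2-{[(1E)-2-{[(tert-butyldimethylsilyl)oxy]methyl}-4-diazo-3-oxobut-1-en-1-yl]oxy}-6-(methoxymethoxy)-4-methylbenzoate | COC(=O)c1c(OCOC)cc(C)cc1O/C=C(CO[Si](C)(C)C(C)(C)C)/C(=O)C=[N+]=[N-] | intermediate
11 | chloroacetaldehyde dimethyl acetal | COC(CCl)OC | starting material
12 | sodium methoxyacetylide | COC#[C-].[Na+] | intermediate
13 | methoxyacetylene | COC#C | intermediate
14 | methyl 2-{[(1Z)-2-{[(tert-butyldimethylsilyl)oxy]methyl}-4-oxobuta-1,3-dien-1-yl]oxy}-6-(methoxymethoxy)-4-methylbenzoate (vinylketene) | COC(=O)c1c(OCOC)cc(C)cc1O/C=C(CO[Si](C)(C)C(C)(C)C)/C=C=O | intermediate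
15 | methyl 2-{[(1Z)-3-[(tert-butyldimethylsilyl)oxy]-2-(2-methoxy-4-oxocyclobut-2-en-1-yl)prop-1-en-1-yl]oxy}-6-(methoxymethoxy)-4-methylbenzoate (racemic) | COC(=O)c1c(OCOC)cc(C)cc1O/C=C(CO[Si](C)(C)C(C)(C)C)/C1C(=O)C=C1OC | intermediate
16 | methyl 2-{[(1Z,3E)-2-{[(tert-butyldimethylsilyl)oxy]methyl}-4-methoxy-6-oxohexa-1,3,5-trien-1-yl]oxy}-6-(methoxymethoxy)-4-methylbenzoate (dienylketene) | COC(=O)c1c(OCOC)cc(C)cc1O/C=C(CO[Si](C)(C)C(C)(C)C)/C=C(OC)\C=C=O | intermediate
17 | methyl 2-{[2-{[(tert-butyldimethylsilyl)oxy]methyl}-4-methoxy-6-oxocyclohexa-2,4-dien-1-yl]oxy}-6-(methoxymethoxy)-4-methylbenzoate (racemic) | COC(=O)c1c(OCOC)cc(C)cc1OC1C(=O)C=C(OC)C=C1CO[Si](C)(C)C(C)(C)C | intermediate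
18 | methyl 2-[2-{[(tert-butyldimethylsilyl)oxy]methyl}-6-hydroxy-4-methoxyphenoxy]-6-(methoxymethoxy)-4-methylbenzoate | COC(=O)c1c(OCOC)cc(C)cc1Oc1c(O)cc(OC)cc1CO[Si](C)(C)C(C)(C)C | intermediate
19 | methyl 2-hydroxy-6-[2-hydroxy-6-(hydroxymethyl)-4-methoxyphenoxy]-4-methylbenzoate | COC(=O)c1c(O)cc(C)cc1Oc1c(O)cc(OC)cc1CO | intermediate
20 | betaethrin A, methyl 2-{2-[(acetyloxy)methyl]-6-hydroxy-4-methoxyphenoxy}-6-hydroxy-4-methylbenzoate | COC(=O)c1c(O)cc(C)cc1Oc1c(O)cc(OC)cc1COC(C)=O | target

Total step count: 9
Longest linear sequence: 7 steps (steps 2, 3, 4, 5, 7, 8 and 9, from but-3-yn-2-one)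

**Steps most likely to fail**

**Step 7.**
- What may go wrong:
  - The vinylketene may be lost to dimerisation, to [2+2] addition onto the enol ether double bond of a second molecule, or to acylation of the phenol as it forms.
  - The aryl enol ether may degrade under the lamp.
  - The 6π closure may lag behind polymerisation of the dienylketene.
- Fallback (sets out from 2, returns at 19): ring B is taken from a bought arene, and the C1'–O bond is made by nucleophilic aromatic substitution on a mirror-symmetric electrophile.
  - Purchased 4-bromo-3,5-dimethylanisole is brominated at both methyl groups (NBS, AIBN, Wohl–Ziegler reaction) to 2-bromo-1,3-bis(bromomethyl)-5-methoxybenzene F1.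
  - Kornblum oxidation (DMSO, NaHCO3) gives 2-bromo-5-methoxybenzene-1,3-dicarbaldehyde F2, in which two ortho formyl groups activate the C–Br bond.
  - Phenol 2 displaces bromide (K2CO3, DMF, 80 °C) to give methyl 2-(2,6-diformyl-4-methoxyphenoxy)-6-(methoxymethoxy)-4-methylbenzoate F3. Its two formyl groups are equivalent, so no regiochemical question arises.
  - One equivalent of mCPBA (Baeyer–Villiger oxidation, aryl migration helped by the ortho aryloxy donor) converts one formyl group into the formate, methyl 2-[2-formyl-6-(formyloxy)-4-methoxyphenoxy]-6-(methoxymethoxy)-4-methylbenzoate F4.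
  - NaBH4 in MeOH at 0 °C reduces the other formyl group and cleaves the formate to methyl 2-[2-hydroxy-6-(hydroxymethyl)-4-methoxyphenoxy]-6-(methoxymethoxy)-4-methylbenzoate F5.
  - The conditions of step 8 remove the MOM group to reach 19.

**Step 2.**
- What may go wrong:
  - Formaldehyde may polymerise on the Lewis acid faster than the allenolate captures it.
  - The allenolate may be protonated to the plain β-iodo enone.
  - The adduct may take up further formaldehyde.
- Fallback (sets out from 2, with purchased methyl vinyl ketone in the place of 3, and returns at 7): the hydroxymethyl group is placed on an enone first and the halogen afterwards.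
  - Methyl vinyl ketone and aqueous formaldehyde under DABCO catalysis (Morita–Baylis–Hillman reaction) would give 3-(hydroxymethyl)but-3-en-2-one F6.
  - TBSCl and imidazole give 3-{[(tert-butyldimethylsilyl)oxy]methyl}but-3-en-2-one F7.
  - Addition of Br2 in CH2Cl2 gives racemic 3,4-dibromo-3-{[(tert-butyldimethylsilyl)oxy]methyl}butan-2-one F8.
  - Dehydrobromination with Et3N, which removes the more acidic hydrogen of the CH2Br group, gives (3E)-4-bromo-3-{[(tert-butyldimethylsilyl)oxy]methyl}but-3-en-2-one F9.
  - F9 takes the place of 6 under the conditions of step 4 and gives 7 with phenol 2.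

**Step 5.**
- What may go wrong:
  - The amide base or the enolate may attack the aryl enol ether or the ring A ester.
  - Acylation may occur on oxygen instead of carbon.
  - The aryloxy group may be lost by hydrolysis in the moist amine medium of the transfer stage.
- Fallback (sets out from 6 and 2, returns at 10): the order of events is inverted, so the strong base never meets ring A.
  - Iodo enone 6 is enolised (LiN(SiMe3)2, THF, −78 °C) and acylated with CF3CO2CH2CF3 to (5Z)-5-{[(tert-butyldimethylsilyl)oxy]methyl}-1,1,1-trifluoro-6-iodohex-5-ene-2,4-dione F10.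
  - MsN3 and Et3N convert it into (3Z)-3-{[(tert-butyldimethylsilyl)oxy]methyl}-1-diazo-4-iodobut-3-en-2-one F11.
  - The base-stable diazo ketone then undergoes the vinylic substitution of step 4 with phenol 2 (Cs2CO3, MeCN) to give 10.

**Further compounds**
F1 | step 7 | 2-bromo-1,3-bis(bromomethyl)-5-methoxybenzene | COc1cc(CBr)c(Br)c(CBr)c1
F2 | step 7 | 2-bromo-5-methoxybenzene-1,3-dicarbaldehyde | COc1cc(C=O)c(Br)c(C=O)c1
F3 | step 7 | methyl 2-(2,6-diformyl-4-methoxyphenoxy)-6-(methoxymethoxy)-4-methylbenzoate | COC(=O)c1c(OCOC)cc(C)cc1Oc1c(C=O)cc(OC)cc1C=O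
F4 | step 7 | methyl 2-[2-formyl-6-(formyloxy)-4-methoxyphenoxy]-6-(methoxymethoxy)-4-methylbenzoate | COC(=O)c1c(OCOC)cc(C)cc1Oc1c(OC=O)cc(OC)cc1C=O
F5 | step 7 | methyl 2-[2-hydroxy-6-(hydroxymethyl)-4-methoxyphenoxy]-6-(methoxymethoxy)-4-methylbenzoate | COC(=O)c1c(OCOC)cc(C)cc1Oc1c(O)cc(OC)cc1CO
F6 | step 2 | 3-(hydroxymethyl)but-3-en-2-one | CC(=O)C(=C)CO
F7 | step 2 | 3-{[(tert-butyldimethylsilyl)oxy]methyl}but-3-en-2-one | CC(=O)C(=C)CO[Si](C)(C)C(C)(C)C
F8 | step 2 | 3,4-dibromo-3-{[(tert-butyldimethylsilyl)oxy]methyl}butan-2-one (racemic) | CC(=O)C(Br)(CBr)CO[Si](C)(C)C(C)(C)C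
F9 | step 2 | (3E)-4-bromo-3-{[(tert-butyldimethylsilyl)oxy]methyl}but-3-en-2-one | CC(=O)/C(CO[Si](C)(C)C(C)(C)C)=C/Br
F10 | step 5 | (5Z)-5-{[(tert-butyldimethylsilyl)oxy]methyl}-1,1,1-trifluoro-6-iodohex-5-ene-2,4-dione | O=C(CC(=O)/C(CO[Si](C)(C)C(C)(C)C)=C\I)C(F)(F)F
F11 | step 5 | (3Z)-3-{[(tert-butyldimethylsilyl)oxy]methyl}-1-diazo-4-iodobut-3-en-2-one | [N-]=[N+]=CC(=O)/C(CO[Si](C)(C)C(C)(C)C)=C\I
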